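**Retrosynthetic overview**
1. Ring B is closed last: the C8–C9 bond comes from a type 2 intramolecular carbonyl-ene reaction of α-bromo aldehyde 23, which sets C9 and leaves the exocyclic C7=CH2.
2. C10–Br comes from catalyst-controlled enamine α-bromination of aldehyde 22, whose isopropenyl and aldehyde arms are made from the ester and vinyl groups of 15.
3. Bold key step: ring A and the spiro carbon C6 are formed together by a 6-exo ester-enolate alkylation (13 → 15) around a vicinal bromochloride that is already in place; the chair transition state sets C6 relative to C2/C3.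
4. C2–Br and C3–Cl are set on an open chain by titanium-mediated enantioselective bromochlorination of the Z allylic alcohol 8 (from 4-bromobut-1-yne), not by halogenating a ring alkene.
5. Ring order: ring A first, ring B second; no Diels–Alder step and no late-stage dihalogenation.

Assumption: atoms carry chamigrane labels (ring A = C1–C6 with Br on C2 and Cl/CH3 on C3, C6 = spiro carbon, ring B = C6–C11 with C7=C14H2, C9–OH, C10–Br, C11 gem-dimethyl), and in the two catalyst-controlled steps (4 and 12) the ligand or catalyst enantiomer is the one that gives the drawn configuration, both enantiomers being available.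

**Route**

Step 1
Reactants: 1 4-bromobut-1-yne; 2 methyl chloroformate
Product: 4 methyl 5-bromopent-2-ynoate, via lithium 4-bromobut-1-yn-1-ide 3 (not isolated)
Conditions: n-BuLi, THF, −78 °C; then 2, −78 to −20 °C
Reagents that add atoms: none
Why: Deprotonation of the terminal alkyne and C-acylation of the lithium acetylide by the chloroformate are fast at −78 °C, where the primary bromide is inert; no stereocentre is formed.

Step 2
Reactants: 4 methyl 5-bromopent-2-ynoate
Product: 6 methyl (Z)-5-bromo-3-methylpent-2-enoate, via lithium alkenyl(methyl)cuprate 5 (not isolated)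
Conditions: Me2CuLi (from MeLi and CuI), THF, −78 °C; MeOH quench at −78 °C
Reagents that add atoms: lithium dimethylcuprate, [Li+].C[Cu-]C
Why: Syn carbocupration of the ynoate (organocuprate conjugate addition) followed by protonation with retention at −78 °C places the new methyl trans to the ester, giving the Z (nerol-type) alkene that later becomes the trans Br/Cl pair, while the primary bromide does not couple at this temperature.

Step 3
Reactants: 6 methyl (Z)-5-bromo-3-methylpent-2-enoate
Product: 8 (Z)-5-bromo-3-methylpent-2-en-1-ol, via (Z)-5-bromo-3-methylpent-2-enal 7 (not isolated)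
Conditions: iBu2AlH (2.5 equiv), CH2Cl2, −78 °C
Reagents that add atoms: none
Why: 1,2-Hydride reduction of the enoate by iBu2AlH gives the allylic alcohol without touching the alkene geometry or the alkyl bromide.

Step 4
Reactants: 8 (Z)-5-bromo-3-methylpent-2-en-1-ol
Product: 9 (2S,3S)-2,5-dibromo-3-chloro-3-methylpentan-1-ol
Conditions: NBS, ClTi(OiPr)3 (1.1 equiv), chiral tridentate Schiff-base (salicylaldimine amino alcohol) ligand (20 mol %), hexanes, −20 °C
Reagents that add atoms: N-bromosuccinimide, O=C1CCC(=O)N1Br; chlorotitanium triisopropoxide, CC(C)O[Ti](Cl)(OC(C)C)OC(C)C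
Why: Titanium-mediated catalytic enantioselective bromochlorination of an allylic alcohol: the titanium-bound allylic alkoxide takes Br+ from NBS on the ligand-selected alkene face and chloride is passed from titanium to the more substituted C3 anti to bromine, so anti addition across the Z alkene sets C2 and C3 together as S,S.

Step 5
Reactants: 9 (2S,3S)-2,5-dibromo-3-chloro-3-methylpentan-1-ol
Product: 10 (2S,3S)-2,5-dibromo-3-chloro-3-methylpentyl trifluoromethanesulfonate
Conditions: Tf2O, 2,6-lutidine, CH2Cl2, −78 °C; used cold at once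
Reagents that add atoms: trifluoromethanesulfonic anhydride, O=S(=O)(OS(=O)(=O)C(F)(F)F)C(F)(F)F
Why: O-Sulfonylation of the primary alcohol with a weak hindered base gives the triflate without epoxide formation from the neighbouring bromide and without touching C2 or C3.

Step 6
Reactants: 11 methyl 3,3-dimethylpent-4-enoate; 10 (2S,3S)-2,5-dibromo-3-chloro-3-methylpentyl trifluoromethanesulfonate
Product: 13 methyl 2-[(2S,3S)-2,5-dibromo-3-chloro-3-methylpentyl]-3,3-dimethylpent-4-enoate, via lithium ester enolate 12 (not isolated)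
Conditions: LiN(iPr)2 (1.05 equiv per 11), THF, −78 °C; then 10 (0.85 equiv), −78 to −40 °C
Reagents that add atoms: none
Why: SN2 alkylation of a lithium ester enolate by a primary triflate at −78 °C is far faster than attack on either C–Br bond, forming the C6–C1 bond; the new α-stereocentre is a mixture that is erased in step 7.

Step 7
Reactants: 13 methyl 2-[(2S,3S)-2,5-dibromo-3-chloro-3-methylpentyl]-3,3-dimethylpent-4-enoate
Product: 15 methyl (1R,3S,4S)-3-bromo-4-chloro-4-methyl-1-(2-methylbut-3-en-2-yl)cyclohexane-1-carboxylate, via lithium enolate 14 (not isolated)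
Conditions: LiN(iPr)2 (1.3 equiv), THF/DMPU, 0.01 M, −78 to 0 °C
Reagents that add atoms: none
Why: Intramolecular 6-exo-tet ester-enolate alkylation closes ring A and creates the quaternary spiro carbon C6 through a chair transition state with the bulky 2-methylbut-3-en-2-yl group equatorial, the enolate carbon (future C7) axial and C2–Br and C3–Cl equatorial (C3–CH3 axial), because the other chair would push C2–Br 1,3-syn-axial onto the enolate oxygen; Br therefore ends trans to the ester and cis to the tert-alkyl group, and 3-exo closure onto C2–Br is suppressed at that secondary carbon flanked by the fully substituted C3.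

Step 8
Reactants: 15 methyl (1R,3S,4S)-3-bromo-4-chloro-4-methyl-1-(2-methylbut-3-en-2-yl)cyclohexane-1-carboxylate
Product: 17 2-[(1R,3S,4S)-3-bromo-4-chloro-4-methyl-1-(2-methylbut-3-en-2-yl)cyclohexyl]propan-2-ol, via methyl ketone 16 (not isolated)
Conditions: MeLi, CeCl3, THF, −78 to 0 °C
Reagents that add atoms: methyllithium, C[Li]
Why: Double 1,2-addition of the weakly basic, strongly nucleophilic organocerium reagent to the hindered ester gives the tertiary alcohol without enolising the intermediate ketone or eliminating the ring halides, which are locked equatorial.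

Step 9
Reactants: 17 2-[(1R,3S,4S)-3-bromo-4-chloro-4-methyl-1-(2-methylbut-3-en-2-yl)cyclohexyl]propan-2-ol
Product: 19 (1S,2S,4S)-2-bromo-1-chloro-1-methyl-4-(2-methylbut-3-en-2-yl)-4-(prop-1-en-2-yl)cyclohexane, via chlorosulfite ester 18 (not isolated)
Conditions: SOCl2, pyridine, CH2Cl2, −20 to 0 °C
Reagents that add atoms: none
Why: E2 dehydration of the chlorosulfite by pyridine can only take a methyl hydrogen because C6 is quaternary, so the isopropenyl group is the sole alkene and the basic medium avoids a free cation next to C6.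

Step 10
Reactants: 19 (1S,2S,4S)-2-bromo-1-chloro-1-methyl-4-(2-methylbut-3-en-2-yl)-4-(prop-1-en-2-yl)cyclohexane
Product: 21 3-[(1S,3S,4S)-3-bromo-4-chloro-4-methyl-1-(prop-1-en-2-yl)cyclohexyl]-3-methylbutan-1-ol, via trialkylborane 20 (not isolated)
Conditions: Sia2BH (from BH3·THF and 2-methylbut-2-ene), THF, 0 °C; then H2O2, NaOH (aq), 0 °C
Reagents that add atoms: hydrogen peroxide, OO
Why: Anti-Markovnikov hydroboration–oxidation with the bulky dialkylborane selects the monosubstituted vinyl group over the 1,1-disubstituted isopropenyl group, which is buried between C6 and C11, and gives the primary C9 alcohol.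

Step 11
Reactants: 21 3-[(1S,3S,4S)-3-bromo-4-chloro-4-methyl-1-(prop-1-en-2-yl)cyclohexyl]-3-methylbutan-1-ol
Product: 22 3-[(1S,3S,4S)-3-bromo-4-chloro-4-methyl-1-(prop-1-en-2-yl)cyclohexyl]-3-methylbutanal
Conditions: Dess–Martin periodinane, CH2Cl2, rt
Reagents that add atoms: none
Why: Dess–Martin oxidation converts the primary alcohol to the aldehyde under neutral conditions that leave the alkene and both halides untouched.

Step 12
Reactants: 22 3-[(1S,3S,4S)-3-bromo-4-chloro-4-methyl-1-(prop-1-en-2-yl)cyclohexyl]-3-methylbutanal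
Product: 23 (2S)-2-bromo-3-[(1S,3S,4S)-3-bromo-4-chloro-4-methyl-1-(prop-1-en-2-yl)cyclohexyl]-3-methylbutanal
Conditions: (2R,5R)-2,5-diphenylpyrrolidine (20 mol %), PhCO2H (20 mol %), 4,4-dibromo-2,6-di-tert-butylcyclohexa-2,5-dien-1-one, CH2Cl2/pentane, −40 °C; cold silica plug, used at once
Reagents that add atoms: 4,4-dibromo-2,6-di-tert-butylcyclohexa-2,5-dien-1-one, O=C1C(C(C)(C)C)=CC(Br)(Br)C=C1C(C)(C)C
Why: Enamine-catalysed asymmetric α-bromination, in which the chiral pyrrolidine shields one face of the E enamine of this neopentyl-type aldehyde, sets C10 under catalyst control independent of the remote C6 centre, and the mild Br+ donor does not attack the isopropenyl group.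

Step 13
Reactants: 23 (2S)-2-bromo-3-[(1S,3S,4S)-3-bromo-4-chloro-4-methyl-1-(prop-1-en-2-yl)cyclohexyl]-3-methylbutanal
Product: 24 (3R,4S,6S,8S,9S)-4,8-dibromo-9-chloro-5,5,9-trimethyl-1-methylidenespiro[5.5]undecan-3-ol (target)
Conditions: Me2AlCl (1.5 equiv), CH2Cl2, −78 °C
Reagents that add atoms: none
Why: Lewis-acid-promoted type 2 intramolecular carbonyl-ene reaction: the isopropenyl CH2 adds to the activated aldehyde through a chair with C10–Br equatorial and anti to the forming C8–C9 bond (Felkin–Anh) and the carbonyl oxygen axial so it can take a methyl hydrogen, which closes ring B, gives the exocyclic C7=CH2 and sets the C9–OH cis to Br.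

**Compound list**
1 | 4-bromobut-1-yne | C#CCCBr | starting material
2 | methyl chloroformate | COC(=O)Cl | starting material
3 | lithium 4-bromobut-1-yn-1-ide | [Li]C#CCCBr | intermediate
4 | methyl 5-bromopent-2-ynoate | COC(=O)C#CCCBr | intermediate
5 | lithium [(E)-5-bromo-1-methoxy-3-methyl-1-oxopent-2-en-2-yl](methyl)cuprate (Cu cis to the new methyl) | COC(=O)/C([Cu-]C)=C(/C)CCBr.[Li+] | intermediate
6 | methyl (Z)-5-bromo-3-methylpent-2-enoate | COC(=O)/C=C(/C)CCBr | intermediate
7 | (Z)-5-bromo-3-methylpent-2-enal | O=C/C=C(/C)CCBr | intermediate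
8 | (Z)-5-bromo-3-methylpent-2-en-1-ol | OC/C=C(/C)CCBr | intermediate
9 | (2S,3S)-2,5-dibromo-3-chloro-3-methylpentan-1-ol | BrCC[C@](C)(Cl)[C@@H](Br)CO | intermediate
10 | (2S,3S)-2,5-dibromo-3-chloro-3-methylpentyl trifluoromethanesulfonate | BrCC[C@](C)(Cl)[C@@H](Br)COS(=O)(=O)C(F)(F)F | intermediate
11 | methyl 3,3-dimethylpent-4-enoate | COC(=O)CC(C)(C)C=C | starting material
12 | lithium 1-methoxy-3,3-dimethylpenta-1,4-dien-1-olate | C=CC(C)(C)C=C(OC)O[Li] | intermediate
13 | methyl 2-[(2S,3S)-2,5-dibromo-3-chloro-3-methylpentyl]-3,3-dimethylpent-4-enoate (both epimers at the ester α-carbon) | BrCC[C@](C)(Cl)[C@@H](Br)CC(C(=O)OC)C(C)(C)C=C | intermediate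
14 | lithium 2-[(2S,3S)-2,5-dibromo-3-chloro-3-methylpentyl]-1-methoxy-3,3-dimethylpenta-1,4-dien-1-olate | BrCC[C@](C)(Cl)[C@@H](Br)CC(=C(OC)O[Li])C(C)(C)C=C | intermediate
15 | methyl (1R,3S,4S)-3-bromo-4-chloro-4-methyl-1-(2-methylbut-3-en-2-yl)cyclohexane-1-carboxylate (Br trans to Cl, Br trans to the ester) | C=CC(C)(C)[C@@]1(C(=O)OC)CC[C@](C)(Cl)[C@@H](Br)C1 | intermediate
16 | 1-[(1R,3S,4S)-3-bromo-4-chloro-4-methyl-1-(2-methylbut-3-en-2-yl)cyclohexyl]ethan-1-one | C=CC(C)(C)[C@@]1(C(C)=O)CC[C@](C)(Cl)[C@@H](Br)C1 | intermediate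
17 | 2-[(1R,3S,4S)-3-bromo-4-chloro-4-methyl-1-(2-methylbut-3-en-2-yl)cyclohexyl]propan-2-ol | C=CC(C)(C)[C@@]1(C(C)(C)O)CC[C@](C)(Cl)[C@@H](Br)C1 | intermediate
18 | 2-[(1R,3S,4S)-3-bromo-4-chloro-4-methyl-1-(2-methylbut-3-en-2-yl)cyclohexyl]propan-2-yl chlorosulfite | C=CC(C)(C)[C@@]1(C(C)(C)OS(Cl)=O)CC[C@](C)(Cl)[C@@H](Br)C1 | intermediate
19 | (1S,2S,4S)-2-bromo-1-chloro-1-methyl-4-(2-methylbut-3-en-2-yl)-4-(prop-1-en-2-yl)cyclohexane | C=CC(C)(C)[C@@]1(C(C)=C)CC[C@](C)(Cl)[C@@H](Br)C1 | intermediate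
20 | {3-[(1S,3S,4S)-3-bromo-4-chloro-4-methyl-1-(prop-1-en-2-yl)cyclohexyl]-3-methylbutyl}bis(3-methylbutan-2-yl)borane | CC(C)C(C)B(CCC(C)(C)[C@@]1(C(C)=C)CC[C@](C)(Cl)[C@@H](Br)C1)C(C)C(C)C | intermediate
21 | 3-[(1S,3S,4S)-3-bromo-4-chloro-4-methyl-1-(prop-1-en-2-yl)cyclohexyl]-3-methylbutan-1-ol | OCCC(C)(C)[C@@]1(C(C)=C)CC[C@](C)(Cl)[C@@H](Br)C1 | intermediate
22 | 3-[(1S,3S,4S)-3-bromo-4-chloro-4-methyl-1-(prop-1-en-2-yl)cyclohexyl]-3-methylbutanal | O=CCC(C)(C)[C@@]1(C(C)=C)CC[C@](C)(Cl)[C@@H](Br)C1 | intermediate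
23 | (2S)-2-bromo-3-[(1S,3S,4S)-3-bromo-4-chloro-4-methyl-1-(prop-1-en-2-yl)cyclohexyl]-3-methylbutanal | O=C[C@@H](Br)C(C)(C)[C@@]1(C(C)=C)CC[C@](C)(Cl)[C@@H](Br)C1 | intermediate
24 | (3R,4S,6S,8S,9S)-4,8-dibromo-9-chloro-5,5,9-trimethyl-1-methylidenespiro[5.5]undecan-3-ol (chamigrane labels 2S,3S,6S,9R,10S) | C=C1C[C@@H](O)[C@@H](Br)C(C)(C)[C@]12CC[C@](C)(Cl)[C@@H](Br)C2 | target

**Step count**
Total steps: 13. Longest linear sequence: 13 steps (1 → 24); compounds 2 and 11 are purchased and enter directly.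

**Three steps most likely to fail, with fallbacks**

Step 7 (ring A and spiro-centre closure; it also depends on the triflate alkylation of step 6). The enolate must be formed at a very hindered C–H in the presence of three C–halogen bonds. It may instead close a cyclopropane onto C2–Br, or give a poor C6 ratio. The fallback reverses the order in which the two C–C bonds to C6 are made, so that no enolate ever sits 1,3 to C2–Br. It sets out from alcohol 9 and comes back at 15. Silylation of 9 (TBSCl, imidazole, CH2Cl2) gives tert-butyl{[(2S,3S)-2,5-dibromo-3-chloro-3-methylpentyl]oxy}dimethylsilane F1. The lithium enolate 12 is alkylated at the unhindered primary bromide of F1 (THF/DMPU, −78 to 0 °C) to give methyl 2-[(3S,4S)-4-bromo-5-{[tert-butyl(dimethyl)silyl]oxy}-3-chloro-3-methylpentyl]-3,3-dimethylpent-4-enoate F2. HF·pyridine then frees methyl 2-[(3S,4S)-4-bromo-3-chloro-5-hydroxy-3-methylpentyl]-3,3-dimethylpent-4-enoate F3, and TsCl/pyridine gives methyl 2-[(3S,4S)-4-bromo-3-chloro-3-methyl-5-(tosyloxy)pentyl]-3,3-dimethylpent-4-enoate F4. LiN(iPr)2 in THF/DMPU closes the C6–C1 bond through the same chair (tert-alkyl equatorial, Br and Cl equatorial) and returns to 15.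

Step 12 (α-bromination). The aldehyde carries an exceptionally bulky β-quaternary group, so enamine formation or bromine transfer may be slow or poorly selective. The fallback replaces catalyst control by auxiliary control; it sets out from aldehyde 22 and comes back at 23. Pinnick oxidation (NaClO2, NaH2PO4, 2-methylbut-2-ene) gives 3-[(1S,3S,4S)-3-bromo-4-chloro-4-methyl-1-(prop-1-en-2-yl)cyclohexyl]-3-methylbutanoic acid F5. Acylation of (S)-4-benzyl-1,3-oxazolidin-2-one (PivCl, Et3N, LiCl, THF) gives (4S)-4-benzyl-3-{3-[(1S,3S,4S)-3-bromo-4-chloro-4-methyl-1-(prop-1-en-2-yl)cyclohexyl]-3-methylbutanoyl}-1,3-oxazolidin-2-one F6. The Z boron enolate (Bu2BOTf, iPr2NEt, −78 °C) is brominated by NBS on the face away from the benzyl group to give (4S)-4-benzyl-3-{(2S)-2-bromo-3-[(1S,3S,4S)-3-bromo-4-chloro-4-methyl-1-(prop-1-en-2-yl)cyclohexyl]-3-methylbutanoyl}-1,3-oxazolidin-2-one F7. LiBH4 (THF/MeOH, 0 °C) removes the auxiliary to give (2S)-2-bromo-3-[(1S,3S,4S)-3-bromo-4-chloro-4-methyl-1-(prop-1-en-2-yl)cyclohexyl]-3-methylbutan-1-ol F8, and Dess–Martin oxidation returns 23.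

Step 13 (ene ring closure). The axial-oxygen chair places the forming C9–O bond 1,3-syn-axial to one C11 methyl, so the closure may give the equatorial alcohol or a mixture. The fallback moves control of C9 from the pericyclic transition state to a hydride reduction; it sets out from 23 and comes back at 24. The ene product of the wrong configuration, (3S,4S,6S,8S,9S)-4,8-dibromo-9-chloro-5,5,9-trimethyl-1-methylidenespiro[5.5]undecan-3-ol F9 (alone or mixed with 24), is oxidised with Dess–Martin periodinane to (4S,6S,8S,9S)-4,8-dibromo-9-chloro-5,5,9-trimethyl-1-methylidenespiro[5.5]undecan-3-one F10. Reduction with iBu2AlH at −78 °C delivers hydride from the equatorial side, away from the axial C11 methyl, giving the axial alcohol cis to the equatorial bromine, which is 24.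

**Further compounds**
F1 | step 7 | tert-butyl{[(2S,3S)-2,5-dibromo-3-chloro-3-methylpentyl]oxy}dimethylsilane | BrCC[C@](C)(Cl)[C@@H](Br)CO[Si](C)(C)C(C)(C)C
F2 | step 7 | methyl 2-[(3S,4S)-4-bromo-5-{[tert-butyl(dimethyl)silyl]oxy}-3-chloro-3-methylpentyl]-3,3-dimethylpent-4-enoate | C=CC(C)(C)C(C(=O)OC)CC[C@](C)(Cl)[C@@H](Br)CO[Si](C)(C)C(C)(C)C
F3 | step 7 | methyl 2-[(3S,4S)-4-bromo-3-chloro-5-hydroxy-3-methylpentyl]-3,3-dimethylpent-4-enoate | C=CC(C)(C)C(C(=O)OC)CC[C@](C)(Cl)[C@@H](Br)CO
F4 | step 7 | methyl 2-[(3S,4S)-4-bromo-3-chloro-3-methyl-5-(tosyloxy)pentyl]-3,3-dimethylpent-4-enoate | C=CC(C)(C)C(C(=O)OC)CC[C@](C)(Cl)[C@@H](Br)COS(=O)(=O)c1ccc(C)cc1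
F5 | step 12 | 3-[(1S,3S,4S)-3-bromo-4-chloro-4-methyl-1-(prop-1-en-2-yl)cyclohexyl]-3-methylbutanoic acid | OC(=O)CC(C)(C)[C@@]1(C(C)=C)CC[C@](C)(Cl)[C@@H](Br)C1
F6 | step 12 | (4S)-4-benzyl-3-{3-[(1S,3S,4S)-3-bromo-4-chloro-4-methyl-1-(prop-1-en-2-yl)cyclohexyl]-3-methylbutanoyl}-1,3-oxazolidin-2-one | O=C(CC(C)(C)[C@@]1(C(C)=C)CC[C@](C)(Cl)[C@@H](Br)C1)N1[C@@H](Cc2ccccc2)COC1=O
F7 | step 12 | (4S)-4-benzyl-3-{(2S)-2-bromo-3-[(1S,3S,4S)-3-bromo-4-chloro-4-methyl-1-(prop-1-en-2-yl)cyclohexyl]-3-methylbutanoyl}-1,3-oxazolidin-2-one | O=C([C@@H](Br)C(C)(C)[C@@]1(C(C)=C)CC[C@](C)(Cl)[C@@H](Br)C1)N1[C@@H](Cc2ccccc2)COC1=O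
F8 | step 12 | (2S)-2-bromo-3-[(1S,3S,4S)-3-bromo-4-chloro-4-methyl-1-(prop-1-en-2-yl)cyclohexyl]-3-methylbutan-1-ol | OC[C@@H](Br)C(C)(C)[C@@]1(C(C)=C)CC[C@](C)(Cl)[C@@H](Br)C1
F9 | step 13 | (3S,4S,6S,8S,9S)-4,8-dibromo-9-chloro-5,5,9-trimethyl-1-methylidenespiro[5.5]undecan-3-ol | C=C1C[C@H](O)[C@@H](Br)C(C)(C)[C@]12CC[C@](C)(Cl)[C@@H](Br)C2
F10 | step 13 | (4S,6S,8S,9S)-4,8-dibromo-9-chloro-5,5,9-trimethyl-1-methylidenespiro[5.5]undecan-3-one | C=C1CC(=O)[C@@H](Br)C(C)(C)[C@]12CC[C@](C)(Cl)[C@@H](Br)C2
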